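All constants stand for no real mixture; the flask was simulated.

How much target can you take from this flask, and does waiting help or hurt? South, south-west and west share a recipe and differ in time.

| setting | south | west | south-west |
|---|---|---|---|
| substrate | 10 mM | 10 mM | 10 mM |
| reagent | 1.10 equiv | 1.10 equiv | 1.10 equiv |
| free catalyst | 0.51 mol% | 0.51 mol% | 0.51 mol% |
| added ligand | 0.22 mM | 0.22 mM | 0.22 mM |
| time | 5.0 s | 20 s | 10 s |

    substrate + free catalyst → catalyst intermediate A (k1 = 1.32 × 10⁵ M⁻¹ s⁻¹)
    reagent + catalyst intermediate A → catalyst intermediate B (k2 = 7860 M⁻¹ s⁻¹)
    catalyst intermediate B → by-product + catalyst intermediate C (k3 = 85.0 s⁻¹)
    catalyst intermediate C → free catalyst + target (k4 = 103 s⁻¹)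
    2 catalyst intermediate A → spent catalyst (k5 = 2930 M⁻¹ s⁻¹)
    free catalyst + added ligand ⇌ idle complex (K6 = 2300 M⁻¹, k6 = 1920 M⁻¹ s⁻¹)
    target + by-product → side product (k7 = 44.4 M⁻¹ s⁻¹)

- which of the two there is more of at the end, south (target / side product)
- which of the two there is more of at the end, west (target / side product)
- which of the two there is more of at the end, south-west (target / side product)
- amount of target at the end, in percent of the substrate charged, south
- amount of target at the end, in percent of the substrate charged, west
- amount of target at the end, in percent of the substrate charged, south-west

- in percentages every species weighs as the substrate in it: one spent catalyst counts as two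
- two of one species on the left: rate k times its square, two consumed each time
- run time (south): 5.0 s

My reckoning starts with the supply of target. A catalyst lap is the sum of its waits. The wait for substrate, 0.758 ms, is shorter than the fall of catalyst intermediate B, so I drop it. Reagent shrinks during the run, so I take it at half turnover:

reagent then = 6.00 mM

lap = wait for reagent + fall of intermediate B + fall of intermediate C = 42.7 ms

supply = catalyst charge / lap = 0.0510 mM / lap = 1.19 mM s⁻¹

I count the whole catalyst charge as working and hold this supply flat, which is rough.

Now the loss. Each lap gives one target and one by-product, and the burn step, target + by-product → side product, takes one of each. So I set the two equal, and the burn goes as its constant times target squared. Supply stays flat while the burn climbs, so target rises toward the balance level, the amount of target at which the burn removes it as fast as the cycle delivers it: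

balance level = square root of (supply / burn constant) = 5.19 mM

clock = balance level / supply = 4.34 s

target = balance level × tanh(time / clock)

Substrate is the limiting reagent, so I end the supply at charge / supply = 8.37 s. South stops earlier, at 42.5% target, and the larger product there is target.

By the end of supply, target stands at 4.97 mM. After that its reciprocal grows by the burn constant each second. South-west then gives 36.6% and west 13.9%. The larger product is side product in south-west and side product in west.

The forecast gives 39.3% target in south, 35% in south-west and 18% in west. It names target as the larger in south, side product in south-west and side product in west. It starts from the same pairing, “Target and by-product form together”, but it lets the supply slow and steps target by hand, where I hold the supply flat, and its figures differ from mine.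

The simulation gives target 39.7% against side product 18.2% in south, 34.8% against 51.2% in south-west, and 17.6% against 82.0% in west. The forecast's answers stand.

West's low target comes mainly from the burn step: with that step struck out, west holds 99.7% target instead of 17.6%. South's 39.7% lies below its balance level, 51.9% of the charge. Now take the neighbour with 17 mM substrate, same equivalents and loading. The same reckoning puts its supply at 2.55 mM s⁻¹ and its balance level at 7.58 mM, a smaller share of its charge, at 44.6%. That flask gives 36.9% target against 32.2% side product.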